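**Retrosynthetic overview**
- The target is reached by Pd(0) de-allylation of an O-allyl acid; the ring-B CO2H comes from an aldehyde (Pinnick) placed by ortho-specific formylation of a 2-chlorophenol.
- Ring B is aromatised late: a 4,4-dichloro-3-oxocyclohexenyl aryl ether loses HCl; both chlorines are put on the α′ carbon by kinetic enolate chlorination, so Cl ends next to the new OH.
- The diaryl-ether C–O bond is made before aromatisation by addition–elimination of the ring-A phenol on a β-chloro enone from 5-methylcyclohexane-1,3-dione.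
- The dione (the only ring built; ring A is bought aromatic) comes from an intermolecular Michael addition of ethyl acetoacetate to ethyl crotonate, then Dieckmann closure and decarboxylation.
- Ring A comes from 5-iodovanillin by methoxycarbonylation, Dakin-type oxidation and selective 5-O-allylation.

Assumption: the target has no stereocentre and its diaryl-ether axis is not configurationally stable, so it is achiral and needs no enantiocontrol; stereocentres in intermediates are racemic and vanish on aromatisation.

Step 1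
Reactants: 1 ethyl acetoacetate; 2 ethyl (E)-but-2-enoate
Product: 4 ethyl 2-methyl-4,6-dioxocyclohexane-1-carboxylate, via Michael adduct 3 (not isolated)
Conditions: NaOEt, EtOH, reflux; then cold aq. HCl
Reagents that add atoms: none
Why: Michael addition of the acetoacetate enolate to the crotonate β-carbon, then in-pot Dieckmann (intramolecular Claisen) closure of the methyl-ketone enolate on the distal ester, is driven by the stabilised β-diketone enolate; the stereocentres form racemic and are erased later.

Step 2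
Reactants: 4 ethyl 2-methyl-4,6-dioxocyclohexane-1-carboxylate
Product: 6 5-methylcyclohexane-1,3-dione, via keto acid 5 (not isolated)
Conditions: aq. KOH, reflux; then HCl to pH 1, reflux
Reagents that add atoms: none
Why: Saponification and thermal decarboxylation of the β-keto acid (the classical dimedone sequence) give the symmetric dione, whose two carbonyl carbons become the two ring-B oxygens.

Step 3
Reactants: 6 5-methylcyclohexane-1,3-dione
Product: 7 3-chloro-5-methylcyclohex-2-en-1-one
Conditions: (COCl)2, cat. DMF, CH2Cl2, 0 °C to rt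
Reagents that add atoms: oxalyl chloride, ClC(=O)C(=O)Cl
Why: Vilsmeier-type activation of the vinylogous acid and chloride addition–elimination give the vinylogous acid chloride; the symmetry of 6 allows only one (racemic) product.

Step 4
Reactants: 8 4-hydroxy-3-iodo-5-methoxybenzaldehyde (5-iodovanillin)
Product: 9 methyl 5-formyl-2-hydroxy-3-methoxybenzoate
Conditions: Pd(OAc)2 (3 mol %), dppf, Et3N, CO (1 atm), MeOH/DMF, 70 °C
Reagents that add atoms: carbon monoxide, [C-]#[O+]; methanol, CO
Why: Pd-catalysed methoxycarbonylation of the aryl iodide (oxidative addition, CO insertion, methanolysis) tolerates the free phenol and the aldehyde.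

Step 5
Reactants: 9 methyl 5-formyl-2-hydroxy-3-methoxybenzoate
Product: 11 methyl 2,5-dihydroxy-3-methoxybenzoate, via aryl formate 10 (not isolated)
Conditions: mCPBA, CH2Cl2, 0 °C to rt; then MeOH, cat. HCl, rt, N2
Reagents that add atoms: mCPBA, OOC(=O)c1cccc(Cl)c1
Why: Baeyer–Villiger (Dakin-type) oxidation, in which the para-OH makes aryl migration dominant; the formate is cleaved by methanolysis without touching the methyl ester.

Step 6
Reactants: 11 methyl 2,5-dihydroxy-3-methoxybenzoate
Product: 12 methyl 2-hydroxy-3-methoxy-5-(prop-2-en-1-yloxy)benzoate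
Conditions: allyl bromide (1.05 equiv), K2CO3, acetone, 40 °C, N2
Reagents that add atoms: allyl bromide, C=CCBr
Why: Williamson etherification is selective for the unhindered 5-OH because the 2-OH is hydrogen-bonded to the ester and flanked by CO2Me and OMe.

Step 7
Reactants: 7 3-chloro-5-methylcyclohex-2-en-1-one; 12 methyl 2-hydroxy-3-methoxy-5-(prop-2-en-1-yloxy)benzoate
Product: 13 methyl 3-methoxy-2-[(5-methyl-3-oxocyclohex-1-en-1-yl)oxy]-5-(prop-2-en-1-yloxy)benzoate
Conditions: Cs2CO3, MeCN, 60 °C
Reagents that add atoms: none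
Why: Vinylogous nucleophilic acyl substitution (addition–elimination) of the β-chloro enone by the phenoxide forms the hindered diaryl-ether C–O bond without a metal and fixes which ring-B oxygen carries ring A.

Step 8
Reactants: 13 methyl 3-methoxy-2-[(5-methyl-3-oxocyclohex-1-en-1-yl)oxy]-5-(prop-2-en-1-yloxy)benzoate
Product: 15 methyl 2-[(4,4-dichloro-5-methyl-3-oxocyclohex-1-en-1-yl)oxy]-3-methoxy-5-(prop-2-en-1-yloxy)benzoate, via monochloro enone 14 (not isolated)
Conditions: LDA (1.1 equiv), THF, −78 °C, then NCS (1.1 equiv); second LDA/NCS cycle, −78 to −40 °C; aq. NH4Cl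
Reagents that add atoms: N-chlorosuccinimide, O=C1CCC(=O)N1Cl
Why: Stork–Danheiser kinetic deprotonation of the vinylogous ester occurs only at the α′ carbon, and the lithium enolate is chlorinated by NCS; the more acidic α-chloro ketone is deprotonated at the same carbon in the second cycle.

Step 9
Reactants: 15 methyl 2-[(4,4-dichloro-5-methyl-3-oxocyclohex-1-en-1-yl)oxy]-3-methoxy-5-(prop-2-en-1-yloxy)benzoate
Product: 17 methyl 2-(4-chloro-3-hydroxy-5-methylphenoxy)-3-methoxy-5-(prop-2-en-1-yloxy)benzoate, via chlorodienone 16 (not isolated)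
Conditions: DBU (2.5 equiv), MeCN, 50 °C; then 1 M HCl
Reagents that add atoms: none
Why: Base-induced dehydrochlorination gives the cross-conjugated chlorodienone, which tautomerises to the phenol (aromatisation), leaving one chlorine between the new OH and the methyl group.

Step 10
Reactants: 17 methyl 2-(4-chloro-3-hydroxy-5-methylphenoxy)-3-methoxy-5-(prop-2-en-1-yloxy)benzoate
Product: 19 methyl 2-(4-chloro-2-formyl-3-hydroxy-5-methylphenoxy)-3-methoxy-5-(prop-2-en-1-yloxy)benzoate, via benzylic alcohol 18 (not isolated)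
Conditions: MgCl2, Et3N, (CH2O)n, MeCN, reflux; then 1 M HCl
Reagents that add atoms: formaldehyde (as paraformaldehyde), C=O
Why: Casiraghi–Skattebøl magnesium-mediated formylation is specific for positions ortho to the phenol OH, and the only free one lies between OH and the aryloxy group; the benzylic alkoxide is oxidised by a second formaldehyde (Oppenauer-type hydride transfer).

Step 11
Reactants: 19 methyl 2-(4-chloro-2-formyl-3-hydroxy-5-methylphenoxy)-3-methoxy-5-(prop-2-en-1-yloxy)benzoate
Product: 20 3-chloro-2-hydroxy-6-[2-methoxy-6-(methoxycarbonyl)-4-(prop-2-en-1-yloxy)phenoxy]-4-methylbenzoic acid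
Conditions: NaClO2, NaH2PO4, 2-methylbut-2-ene, t-BuOH/THF/H2O, 0 °C to rt
Reagents that add atoms: sodium chlorite, [Na+].[O-]Cl=O
Why: Pinnick (Lindgren) oxidation converts the aldehyde to the acid and leaves the methyl ester, allyl ether and aryl chloride alone; the alkene scavenger removes HOCl, and the ring-B acid is thereby differentiated from the ring-A ester without a protecting group.

Step 12
Reactants: 20 3-chloro-2-hydroxy-6-[2-methoxy-6-(methoxycarbonyl)-4-(prop-2-en-1-yloxy)phenoxy]-4-methylbenzoic acid
Product: 21 3-chloro-2-hydroxy-6-[4-hydroxy-2-methoxy-6-(methoxycarbonyl)phenoxy]-4-methylbenzoic acid (isodihydromaldoxin)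
Conditions: Pd(PPh3)4 (5 mol %), morpholine, THF, rt; then 1 M HCl
Reagents that add atoms: none
Why: Tsuji–Trost de-allylation, in which Pd(0) ionises the allyl aryl ether and morpholine traps the π-allyl, frees the phenol under neutral conditions that spare the ester, acid and Ar–Cl.

**Compound list**
1 | ethyl acetoacetate | CCOC(=O)CC(C)=O | starting material
2 | ethyl (E)-but-2-enoate (ethyl crotonate) | C/C=C/C(=O)OCC | starting material
3 | diethyl 2-acetyl-3-methylpentanedioate (racemic diastereomers) | CCOC(=O)CC(C)C(C(C)=O)C(=O)OCC | intermediate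
4 | ethyl 2-methyl-4,6-dioxocyclohexane-1-carboxylate (racemic) | CCOC(=O)C1C(C)CC(=O)CC1=O | intermediate
5 | 2-methyl-4,6-dioxocyclohexane-1-carboxylic acid (racemic) | OC(=O)C1C(C)CC(=O)CC1=O | intermediate
6 | 5-methylcyclohexane-1,3-dione | CC1CC(=O)CC(=O)C1 | intermediate
7 | 3-chloro-5-methylcyclohex-2-en-1-one (racemic) | CC1CC(Cl)=CC(=O)C1 | intermediate
8 | 4-hydroxy-3-iodo-5-methoxybenzaldehyde (5-iodovanillin) | COc1cc(C=O)cc(I)c1O | starting material
9 | methyl 5-formyl-2-hydroxy-3-methoxybenzoate | COC(=O)c1cc(C=O)cc(OC)c1O | intermediate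
10 | methyl 5-(formyloxy)-2-hydroxy-3-methoxybenzoate | COC(=O)c1cc(OC=O)cc(OC)c1O | intermediate
11 | methyl 2,5-dihydroxy-3-methoxybenzoate | COC(=O)c1cc(O)cc(OC)c1O | intermediate
12 | methyl 2-hydroxy-3-methoxy-5-(prop-2-en-1-yloxy)benzoate | COC(=O)c1cc(OCC=C)cc(OC)c1O | intermediate
13 | methyl 3-methoxy-2-[(5-methyl-3-oxocyclohex-1-en-1-yl)oxy]-5-(prop-2-en-1-yloxy)benzoate (racemic) | COC(=O)c1cc(OCC=C)cc(OC)c1OC1=CC(=O)CC(C)C1 | intermediate
14 | methyl 2-[(4-chloro-5-methyl-3-oxocyclohex-1-en-1-yl)oxy]-3-methoxy-5-(prop-2-en-1-yloxy)benzoate (racemic diastereomers) | COC(=O)c1cc(OCC=C)cc(OC)c1OC1=CC(=O)C(Cl)C(C)C1 | intermediate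
15 | methyl 2-[(4,4-dichloro-5-methyl-3-oxocyclohex-1-en-1-yl)oxy]-3-methoxy-5-(prop-2-en-1-yloxy)benzoate (racemic) | COC(=O)c1cc(OCC=C)cc(OC)c1OC1=CC(=O)C(Cl)(Cl)C(C)C1 | intermediate
16 | methyl 2-[(4-chloro-5-methyl-3-oxocyclohexa-1,4-dien-1-yl)oxy]-3-methoxy-5-(prop-2-en-1-yloxy)benzoate | COC(=O)c1cc(OCC=C)cc(OC)c1OC1=CC(=O)C(Cl)=C(C)C1 | intermediate
17 | methyl 2-(4-chloro-3-hydroxy-5-methylphenoxy)-3-methoxy-5-(prop-2-en-1-yloxy)benzoate | COC(=O)c1cc(OCC=C)cc(OC)c1Oc1cc(C)c(Cl)c(O)c1 | intermediate
18 | methyl 2-[4-chloro-3-hydroxy-2-(hydroxymethyl)-5-methylphenoxy]-3-methoxy-5-(prop-2-en-1-yloxy)benzoate | COC(=O)c1cc(OCC=C)cc(OC)c1Oc1cc(C)c(Cl)c(O)c1CO | intermediate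
19 | methyl 2-(4-chloro-2-formyl-3-hydroxy-5-methylphenoxy)-3-methoxy-5-(prop-2-en-1-yloxy)benzoate | COC(=O)c1cc(OCC=C)cc(OC)c1Oc1cc(C)c(Cl)c(O)c1C=O | intermediate
20 | 3-chloro-2-hydroxy-6-[2-methoxy-6-(methoxycarbonyl)-4-(prop-2-en-1-yloxy)phenoxy]-4-methylbenzoic acid | COC(=O)c1cc(OCC=C)cc(OC)c1Oc1cc(C)c(Cl)c(O)c1C(=O)O | intermediate
21 | isodihydromaldoxin, 3-chloro-2-hydroxy-6-[4-hydroxy-2-methoxy-6-(methoxycarbonyl)phenoxy]-4-methylbenzoic acid (achiral) | COC(=O)c1cc(O)cc(OC)c1Oc1cc(C)c(Cl)c(O)c1C(=O)O | target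

**Totals**
Total step count: 12. Longest linear sequence: 9 steps (1→2→3→7→8→9→10→11→12; the ring-A branch 4→5→6→7…12 is equally long).

**Three steps most likely to fail**

Step 8 (double α′-chlorination). Proton exchange between enolate and α-chloro ketone can leave mixtures of 13, 14 and 15, and NCS can attack the enol-ether carbon if enolisation is incomplete. Fallback: set out from 13, run a single LDA/NCS cycle and isolate 14. Deprotonate 14 again with LDA and trap with PhSeCl to give the α-chloro-α-phenylselanyl ketone F1. Oxidise with H2O2/pyridine in CH2Cl2 at 0 °C to the selenoxide F2, which undergoes syn-elimination across C4–C5 to 16 and tautomerises. The route is rejoined at 17, bypassing 15 and replacing the second chlorination/dehydrochlorination by a selenoxide dehydrogenation.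

Step 10 (ortho-formylation). The only free ortho position lies between the OH and the bulky aryloxy group and may react sluggishly. Fallback: set out from 17 and use Nagata's boron-templated ortho-hydroxymethylation (PhB(OH)2, paraformaldehyde, cat. propionic acid, toluene, reflux with water removal) to give the 2-phenyl-4H-1,3,2-benzodioxaborinine F3. Cleave the boronate with propane-1,3-diol to the benzylic alcohol 18, now isolated, and oxidise with MnO2 in CH2Cl2. The route is rejoined at 19.

Step 7 (ether formation). The phenoxide of 12 is hydrogen-bonded and flanked on both sides, so uncatalysed addition–elimination may be slow and hydrolysis of 7 may compete. Fallback: set out from 6, convert it with PPh3/I2/Et3N in MeCN into 3-iodo-5-methylcyclohex-2-en-1-one F4, and join F4 to 12 by copper-catalysed Ullmann-type O-vinylation (CuI, N,N-dimethylglycine, Cs2CO3, dioxane, 90 °C). The C–O bond is then formed at copper instead of by direct attack, and the route is rejoined at 13.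

**Further compounds**
F1 | step 8 | methyl 2-{[4-chloro-5-methyl-3-oxo-4-(phenylselanyl)cyclohex-1-en-1-yl]oxy}-3-methoxy-5-(prop-2-en-1-yloxy)benzoate | COC(=O)c1cc(OCC=C)cc(OC)c1OC1=CC(=O)C(Cl)([Se]c2ccccc2)C(C)C1
F2 | step 8 | methyl 2-{[4-(benzeneseleninyl)-4-chloro-5-methyl-3-oxocyclohex-1-en-1-yl]oxy}-3-methoxy-5-(prop-2-en-1-yloxy)benzoate | COC(=O)c1cc(OCC=C)cc(OC)c1OC1=CC(=O)C(Cl)([Se](=O)c2ccccc2)C(C)C1
F3 | step 10 | methyl 2-[(8-chloro-7-methyl-2-phenyl-4H-1,3,2-benzodioxaborinin-5-yl)oxy]-3-methoxy-5-(prop-2-en-1-yloxy)benzoate | COC(=O)c1cc(OCC=C)cc(OC)c1Oc1cc(C)c(Cl)c2OB(c3ccccc3)OCc12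
F4 | step 7 | 3-iodo-5-methylcyclohex-2-en-1-one | CC1CC(I)=CC(=O)C1
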